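**Retrosynthetic overview**

1. Locants used in the text: rings A (methylcyclopentane), B (cyclooctene), C (cyclohexane), D (cyclopentanol). Ring C/D carbons are numbered steroid-style: C8H2, C9H, C11H, C12H2, C13 (quaternary, CH3), C14H, C15H(i-Pr), C16H2, C17H(OH); β is the face of the C13 methyl group.
2. Enabling feature: read as its C17 ketone, ring D is a cyclopentanone whose C16–C17 bond is the retron of a 4-pentenal hydroacylation. Its C13–C14 bond (quaternary α-carbon next to the carbon that carries the 1-isopropylvinyl unit C15=C16) is the retron of a Claisen rearrangement. Ring C is a chair with the C13 methyl axial and everything else equatorial, the imprint of a chair–chair transannular transition state of an (E,E)-ten-membered ring.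
3. Disconnections: ring B last, by McMurry coupling of the C9 acetyl group with the ring-A ketone. The exocyclic methylene and the C9 acetyl come from a C11 ketone and a C9 ester by one double methylenation; ring A arrives as Grignard fragment 30. Rings C and D are formed together from the (E,E)-1-oxacyclodeca-2,8-diene 17 by transannular Claisen ring contraction followed in the same pot by rhodium-catalysed hydroacylation.
4. 17 comes from intramolecular ester-enolate alkylation of an acyclic allyl vinyl ether, made by copper-promoted coupling of alkenylboronate 12 with allylic alcohol 4. The C11 stereocentre comes from an oxazolidinone-auxiliary alkylation and relays its configuration through the key step.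
5. Order of ring formation: temporary ten-membered oxacycle → rings C and D (one operation) → ring B; ring A is preformed in fragment 30.

Key step: step 11

Remark on the chemistry: the carbon α to the ester (C9) is epimerisable; it is not controlled in step 10 and is fixed by equilibration in step 12, so formulas show the C9 ester equatorial (9β) throughout.

**Route**

Step 1
Reactants: 1 4-{[tert-butyl(dimethyl)silyl]oxy}but-2-yn-1-ol
Product: 3 (2Z)-4-{[tert-butyl(dimethyl)silyl]oxy}-2-iodobut-2-en-1-ol, via alkenylalane 2 (not isolated)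
Conditions: LiAlH4, AlCl3 (2 mol %), THF, 0 → 25 °C; then I2, −78 → 0 °C
Reagents that add atoms: iodine, II
Why: hydroxyl-directed trans-hydroalumination of the propargylic alcohol under Lewis-acidic alane conditions should place aluminium on the carbinol-proximal carbon and hydride anti on the distal one, and iodinolysis with retention should give the (Z)-2-iodoalkene that fixes the later allyl geometry.

Step 2
Reactants: 3 (2Z)-4-{[tert-butyl(dimethyl)silyl]oxy}-2-iodobut-2-en-1-ol
Product: 4 (2E)-4-{[tert-butyl(dimethyl)silyl]oxy}-2-(propan-2-yl)but-2-en-1-ol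
Conditions: i-PrZnBr (3 equiv), Pd(OAc)2 (2 mol %), CPhos (4 mol %), THF, 25 °C
Reagents that add atoms: isopropylzinc bromide, CC(C)[Zn]Br
Why: Negishi coupling of an alkenyl iodide with a secondary alkylzinc halide proceeds with retention of alkene geometry (the biarylphosphine suppresses isomerisation to n-propyl), so the isopropyl group should end up cis to the silyloxymethyl-bearing carbon.

Step 3
Reactants: 5 4-methylpent-4-enoic acid; 6 (4R)-4-benzyl-1,3-oxazolidin-2-one
Product: 8 (4R)-4-benzyl-3-(4-methylpent-4-enoyl)-1,3-oxazolidin-2-one, via mixed pivalic anhydride 7 (not isolated)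
Conditions: t-BuCOCl, Et3N, THF, −20 °C; then 6, LiCl, 25 °C
Reagents that add atoms: none
Why: N-acylation of the oxazolidinone through the mixed pivalic anhydride is a standard way to load the chiral auxiliary.

Step 4
Reactants: 8 (4R)-4-benzyl-3-(4-methylpent-4-enoyl)-1,3-oxazolidin-2-one
Product: 10 methyl (3S)-3-{[(4R)-4-benzyl-2-oxo-1,3-oxazolidin-3-yl]carbonyl}-5-methylhex-5-enoate, via sodium enolate 9 (not isolated)
Conditions: NaN(SiMe3)2, THF, −78 °C; then BrCH2CO2CH3, −78 → −45 °C
Reagents that add atoms: methyl bromoacetate, COC(=O)CBr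
Why: auxiliary-controlled alkylation (Evans alkylation) of the chelated (Z)-enolate, in which the electrophile should attack the face opposite the benzyl group and so set the C11 stereocentre (S).

Step 5
Reactants: 10 methyl (3S)-3-{[(4R)-4-benzyl-2-oxo-1,3-oxazolidin-3-yl]carbonyl}-5-methylhex-5-enoate
Product: 11 methyl (3S)-3-[methoxy(methyl)carbamoyl]-5-methylhex-5-enoate
Conditions: Al(CH3)3, CH3NHOCH3·HCl, CH2Cl2, −10 → 0 °C
Reagents that add atoms: N,O-dimethylhydroxylamine hydrochloride, CNOC.Cl
Why: transamidation of the N-acyloxazolidinone with the aluminium amide (Weinreb amide formation) removes the auxiliary at 0 °C, where the imide should react much faster than the methyl ester, and lowers the acidity of the C11 hydrogen for step 10.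

Step 6
Reactants: 11 methyl (3S)-3-[methoxy(methyl)carbamoyl]-5-methylhex-5-enoate
Product: 12 methyl (3S,5E)-3-[methoxy(methyl)carbamoyl]-5-methyl-6-(4,4,5,5-tetramethyl-1,3,2-dioxaborolan-2-yl)hex-5-enoate
Conditions: vinylboronic acid pinacol ester (3 equiv), second-generation Grubbs catalyst (5 mol %), CH2Cl2, 40 °C
Reagents that add atoms: vinylboronic acid pinacol ester, C=CB1OC(C)(C)C(C)(C)O1
Why: olefin cross-metathesis of a 1,1-disubstituted alkene with a vinylboronate should give the trisubstituted alkenylboronate with boron trans to the larger CH2 substituent (E), the geometry needed for the chair transition state of step 11.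

Step 7
Reactants: 12 methyl (3S,5E)-3-[methoxy(methyl)carbamoyl]-5-methyl-6-(4,4,5,5-tetramethyl-1,3,2-dioxaborolan-2-yl)hex-5-enoate; 4 (2E)-4-{[tert-butyl(dimethyl)silyl]oxy}-2-(propan-2-yl)but-2-en-1-ol
Product: 13 methyl (3S,5E)-6-{[(2E)-4-{[tert-butyl(dimethyl)silyl]oxy}-2-(propan-2-yl)but-2-en-1-yl]oxy}-3-[methoxy(methyl)carbamoyl]-5-methylhex-5-enoate
Conditions: 4 (3 equiv), Cu(OAc)2 (2 equiv), Et3N (4 equiv), 4 Å molecular sieves, CH2Cl2, air, 25 °C
Reagents that add atoms: none
Why: copper-promoted oxidative coupling of an alkenylboronate with an alcohol (Chan–Lam-type etherification) should form the allyl vinyl ether with retention of alkene geometry at room temperature, far below the temperature of an acyclic Claisen rearrangement.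

Step 8
Reactants: 13 methyl (3S,5E)-6-{[(2E)-4-{[tert-butyl(dimethyl)silyl]oxy}-2-(propan-2-yl)but-2-en-1-yl]oxy}-3-[methoxy(methyl)carbamoyl]-5-methylhex-5-enoate
Product: 14 methyl (3S,5E)-6-{[(2E)-4-hydroxy-2-(propan-2-yl)but-2-en-1-yl]oxy}-3-[methoxy(methyl)carbamoyl]-5-methylhex-5-enoate
Conditions: Bu4NF, THF, 0 °C
Reagents that add atoms: none
Why: fluoride-mediated desilylation frees the primary allylic alcohol without touching the acid-sensitive enol ether.

Step 9
Reactants: 14 methyl (3S,5E)-6-{[(2E)-4-hydroxy-2-(propan-2-yl)but-2-en-1-yl]oxy}-3-[methoxy(methyl)carbamoyl]-5-methylhex-5-enoate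
Product: 15 methyl (3S,5E)-6-{[(2E)-4-bromo-2-(propan-2-yl)but-2-en-1-yl]oxy}-3-[methoxy(methyl)carbamoyl]-5-methylhex-5-enoate
Conditions: CBr4, PPh3, 2,6-lutidine, CH2Cl2, −30 °C
Reagents that add atoms: carbon tetrabromide, BrC(Br)(Br)Br
Why: the Appel reaction under buffered conditions converts the primary allylic alcohol into the bromide by SN2 at the unhindered CH2, with no allylic transposition and no acid to hydrolyse the enol ether.

Step 10
Reactants: 15 methyl (3S,5E)-6-{[(2E)-4-bromo-2-(propan-2-yl)but-2-en-1-yl]oxy}-3-[methoxy(methyl)carbamoyl]-5-methylhex-5-enoate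
Product: 17 methyl (2E,5S,6S,8E)-5-[methoxy(methyl)carbamoyl]-3-methyl-9-(propan-2-yl)-1-oxacyclodeca-2,8-diene-6-carboxylate, via potassium enolate 16 (not isolated)
Conditions: KN(SiMe3)2, THF, syringe-pump addition of 15 (final 0.002 M), −78 → −30 °C; product kept cold and used at once
Reagents that add atoms: none
Why: intramolecular alkylation of the ester enolate (the amide α-hydrogen is tertiary and far less acidic) by the primary allylic bromide under high dilution should close the ten-membered ring, a ring closure of the kind used for (E,E)-cyclodecadienes; the new C9 centre is not controlled here.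

Step 11
Reactants: 17 methyl (2E,5S,6S,8E)-5-[methoxy(methyl)carbamoyl]-3-methyl-9-(propan-2-yl)-1-oxacyclodeca-2,8-diene-6-carboxylate
Product: 19 methyl 6-[methoxy(methyl)carbamoyl]-7a-methyl-1-oxo-3-(propan-2-yl)octahydro-1H-indene-5-carboxylate (trans-fused; 7aβ-CH3, 3aα-H, 3α-isopropyl, 5β-ester, 6α-amide), via ring-C aldehyde 18 (not isolated)
Conditions: ClCH2CH2Cl (degassed, 0.01 M), 80 °C; then [Rh(nbd)(dppe)]BF4 (10 mol %, activated by H2), 25 → 60 °C, same pot
Reagents that add atoms: none
Why: Heating the (E,E)-oxacyclodecadiene triggers a transannular [3,3]-sigmatropic (Claisen) rearrangement that forms C13–C14, contracts the ten-membered ring to ring C and releases the α-quaternary aldehyde 18; cationic monovalent rhodium then inserts into the formyl C–H bond, adds Rh–H across the 1,1-disubstituted alkene and reductively eliminates C16–C17 to give the ring-D ketone. The closest known reaction types are the one-pot Claisen rearrangement/rhodium-catalysed intramolecular hydroacylation of allyl vinyl ethers to cyclopentanones and the germacrene-to-elemene Cope ring contraction of (E,E)-cyclodeca-1,5-dienes. Ring C is closed by transannular ring contraction through a chair six-membered transition state inside the macrocycle (10 → 6), and ring D by C–C reductive elimination from a six-membered acyl–rhodium–alkyl metallacycle (formal 5-endo hydroacylation of a 4-pentenal). C13 and C14 are controlled by the two (E) double bonds, which in the chair–chair transition state put both tether arms equatorial (trans C/D fusion, CH3 axial), while the resident C11 stereocentre selects the absolute sense because its amide must be equatorial to avoid a 1,3-diaxial clash with the C13 methyl group; C15 is controlled by allylic strain in the rhodacycle, which keeps the isopropyl group away from C8H2 and so cis to 14-H. The step needs chair over boat in the rearrangement, secured by the (E,E) geometry and the release of ring strain, and hydroacylation over decarbonylation, favoured by the quaternary α-carbon (no α-hydrogen, gem-disubstituent effect) and the chelating diphosphine.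

Step 12
Reactants: 19 methyl 6-[methoxy(methyl)carbamoyl]-7a-methyl-1-oxo-3-(propan-2-yl)octahydro-1H-indene-5-carboxylate
Product: 20 methyl 1β-hydroxy-6-[methoxy(methyl)carbamoyl]-7a-methyl-3-(propan-2-yl)octahydro-1H-indene-5-carboxylate
Conditions: NaBH4, CH3OH, 0 °C; then NaOCH3 (0.2 equiv), CH3OH, 25 °C
Reagents that add atoms: none
Why: hydride reduction of the cyclopentanone from the face opposite the angular methyl group (as for 17-oxo steroids) should give the 17β-alcohol, and the methoxide treatment equilibrates any C9 epimer to the equatorial ester.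

Step 13
Reactants: 20 methyl 1β-hydroxy-6-[methoxy(methyl)carbamoyl]-7a-methyl-3-(propan-2-yl)octahydro-1H-indene-5-carboxylate
Product: 21 methyl 1β-{[tert-butyl(dimethyl)silyl]oxy}-6-[methoxy(methyl)carbamoyl]-7a-methyl-3-(propan-2-yl)octahydro-1H-indene-5-carboxylate
Conditions: t-BuMe2SiOTf, 2,6-lutidine, CH2Cl2, 0 °C
Reagents that add atoms: tert-butyldimethylsilyl trifluoromethanesulfonate, CC(C)(C)[Si](C)(C)OS(=O)(=O)C(F)(F)F
Why: silylation of the hindered secondary alcohol with the silyl triflate protects it against the Grignard, methylenation, oxidation and low-valent titanium steps.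

Step 14
Reactants: 22 cyclopent-2-en-1-one; 23 ethyl glyoxylate
Product: 26 ethyl (2E)-2-[(2S)-2-methyl-5-oxocyclopentylidene]acetate, via zinc enolate 24 (not isolated), via zinc aldolate 25 (not isolated)
Conditions: Zn(CH3)2, Cu(OTf)2 (1 mol %), chiral binaphthol-derived phosphoramidite ligand (2 mol %, the enantiomer that gives the 3S adduct), toluene, −30 °C; then 23, −30 → 0 °C; then CH3SO2Cl, Et3N, 0 → 25 °C
Reagents that add atoms: dimethylzinc, C[Zn]C
Why: copper-catalysed asymmetric conjugate addition sets the ring-A methyl stereocentre under ligand control, the zinc enolate is trapped regiospecifically by aldol addition, and mesylation with E1cB elimination gives the exocyclic enone (its geometry is immaterial).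

Step 15
Reactants: 26 ethyl (2E)-2-[(2S)-2-methyl-5-oxocyclopentylidene]acetate
Product: 27 ethyl 2-[(1S,2S)-2-methyl-5-oxocyclopentyl]acetate
Conditions: H2 (1 atm), Pd/C (5% palladium on carbon), EtOAc, 25 °C
Reagents that add atoms: none
Why: heterogeneous hydrogenation of the exocyclic alkene from the face opposite the adjacent methyl group should put the new ring hydrogen anti to the methyl group, so the side chain ends up cis to it (the kinetic, contra-thermodynamic 2,3-cis ketone).

Step 16
Reactants: 27 ethyl 2-[(1S,2S)-2-methyl-5-oxocyclopentyl]acetate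
Product: 28 (1R,2S,3S)-2-(2-hydroxyethyl)-3-methylcyclopentan-1-ol
Conditions: LiAlH4, THF, −78 → 0 °C
Reagents that add atoms: none
Why: LiAlH4 reduces ketone and ester at low temperature before the α-centre can epimerise; hydride attack anti to the two cis substituents should give the all-cis diol, whose carbinol configuration is immaterial because it is oxidised in step 22.

Step 17
Reactants: 28 (1R,2S,3S)-2-(2-hydroxyethyl)-3-methylcyclopentan-1-ol
Product: 29 triethyl({(1R,2S,3S)-3-methyl-2-[2-(triethylsilyloxy)ethyl]cyclopentyl}oxy)silane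
Conditions: Et3SiCl (2.5 equiv), imidazole, DMF, 0 → 25 °C
Reagents that add atoms: chlorotriethylsilane, CC[Si](Cl)(CC)CC
Why: bis-silylation protects both hydroxyl groups and avoids activating a free 1,4-diol, which would cyclise to a tetrahydrofuran.

Step 18
Reactants: 29 triethyl({(1R,2S,3S)-3-methyl-2-[2-(triethylsilyloxy)ethyl]cyclopentyl}oxy)silane
Product: 30 {[(1R,2S,3S)-2-(2-bromoethyl)-3-methylcyclopentyl]oxy}(triethyl)silane
Conditions: Ph3PBr2 (1.1 equiv), CH2Cl2, −20 → 0 °C
Reagents that add atoms: dibromotriphenylphosphorane, BrP(Br)(c1ccccc1)(c1ccccc1)c1ccccc1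
Why: dibromotriphenylphosphorane converts a primary silyl ether directly into the bromide (SN2 on the oxyphosphonium intermediate), the hindered secondary silyl ether reacting much more slowly.

Step 19
Reactants: 30 {[(1R,2S,3S)-2-(2-bromoethyl)-3-methylcyclopentyl]oxy}(triethyl)silane; 21 methyl 1β-{[tert-butyl(dimethyl)silyl]oxy}-6-[methoxy(methyl)carbamoyl]-7a-methyl-3-(propan-2-yl)octahydro-1H-indene-5-carboxylate
Product: 32 methyl 1β-{[tert-butyl(dimethyl)silyl]oxy}-7a-methyl-6-{3-[(1S,2S,5R)-2-methyl-5-(triethylsilyloxy)cyclopentyl]propanoyl}-3-(propan-2-yl)octahydro-1H-indene-5-carboxylate, via Grignard reagent 31 (not isolated)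
Conditions: 30, Mg, THF, 25 °C; then 21, THF, −40 → −10 °C
Reagents that add atoms: none
Why: Weinreb ketone synthesis, in which the Grignard reagent adds once to the N-methoxy-N-methylamide through a chelated tetrahedral intermediate and, at low temperature, should do so faster than it attacks the hindered secondary methyl ester.

Step 20
Reactants: 32 methyl 1β-{[tert-butyl(dimethyl)silyl]oxy}-7a-methyl-6-{3-[(1S,2S,5R)-2-methyl-5-(triethylsilyloxy)cyclopentyl]propanoyl}-3-(propan-2-yl)octahydro-1H-indene-5-carboxylate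
Product: 33 the bis-methylenated compound: 32 with the C11 ketone as C(=CH2) and the C9 ester as 1-methoxyethenyl
Conditions: Cp2Ti(CH3)2 (5 equiv), toluene/THF, 70 °C, dark
Reagents that add atoms: dimethyltitanocene, C[Ti](C)(C1C=CC=C1)C1C=CC=C1
Why: titanium-mediated carbonyl methylenation converts the ketone into the exocyclic methylene and the ester into its methyl enol ether in one non-basic operation, so the C11 α-centre should not epimerise.

Step 21
Reactants: 33 the bis-methylenated compound
Product: 34 the hydroxy ketone: C9 acetyl group, C11 C(=CH2) side chain, free ring-A carbinol, 17-O-silyl ether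
Conditions: 0.5 M aq. HCl, THF, 0 → 25 °C
Reagents that add atoms: water, O
Why: mild aqueous acid hydrolyses the methyl enol ether to the methyl ketone and cleaves the triethylsilyl ether, while the hindered tert-butyldimethylsilyl ether and the 1,1-disubstituted alkene should survive.

Step 22
Reactants: 34 the hydroxy ketone
Product: 35 the diketone: C9 acetyl group and ring-A cyclopentanone (2,3-cis)
Conditions: Dess–Martin periodinane, NaHCO3, CH2Cl2, 0 °C; used at once
Reagents that add atoms: none
Why: buffered Dess–Martin oxidation gives the 2,3-cis-disubstituted cyclopentanone under neutral conditions that should not epimerise its α-centre.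

Step 23
Reactants: 35 the diketone
Product: 36 17-O-[tert-butyl(dimethyl)silyl] ether of the target
Conditions: TiCl3(DME)1.5, Zn–Cu couple, DME, reflux, syringe-pump addition of 35 over 30 h
Reagents that add atoms: none
Why: intramolecular McMurry coupling of the two ketones on low-valent titanium under high dilution forms the tetrasubstituted alkene and ring B at once, and the eight-membered ring enforces the cis ring geometry of the double bond.

Step 24
Reactants: 36 17-O-[tert-butyl(dimethyl)silyl] ether of the target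
Product: 37 CNP0510481.1 (target)
Conditions: Bu4NF, THF, 50 °C
Reagents that add atoms: none
Why: fluoride-mediated cleavage of the hindered silyl ether releases the secondary alcohol without affecting the two alkenes.

**Compound list**

1 | 4-{[tert-butyl(dimethyl)silyl]oxy}but-2-yn-1-ol | OCC#CCO[Si](C)(C)C(C)(C)C | starting material
2 | alkenylalane: lithium (2Z)-2-(dihydroalumanyl)-4-{[tert-butyl(dimethyl)silyl]oxy}but-2-en-1-olate | [Li]OC/C([AlH2])=C/CO[Si](C)(C)C(C)(C)C | intermediate
3 | (2Z)-4-{[tert-butyl(dimethyl)silyl]oxy}-2-iodobut-2-en-1-ol | OC/C(I)=C/CO[Si](C)(C)C(C)(C)C | intermediate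
4 | (2E)-4-{[tert-butyl(dimethyl)silyl]oxy}-2-(propan-2-yl)but-2-en-1-ol | OC/C(C(C)C)=C/CO[Si](C)(C)C(C)(C)C | intermediate
5 | 4-methylpent-4-enoic acid | C=C(C)CCC(=O)O | starting material
6 | (4R)-4-benzyl-1,3-oxazolidin-2-one | O=C1N[C@H](Cc2ccccc2)CO1 | starting material
7 | mixed anhydride: 2,2-dimethylpropanoic 4-methylpent-4-enoic anhydride | C=C(C)CCC(=O)OC(=O)C(C)(C)C | intermediate
8 | (4R)-4-benzyl-3-(4-methylpent-4-enoyl)-1,3-oxazolidin-2-one | C=C(C)CCC(=O)N1[C@H](Cc2ccccc2)COC1=O | intermediate
9 | sodium (1Z)-1-[(4R)-4-benzyl-2-oxo-1,3-oxazolidin-3-yl]-4-methylpenta-1,4-dien-1-olate (enolate of 8) | [Na+].C=C(C)C/C=C(\[O-])N1[C@H](Cc2ccccc2)COC1=O | intermediate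
10 | methyl (3S)-3-{[(4R)-4-benzyl-2-oxo-1,3-oxazolidin-3-yl]carbonyl}-5-methylhex-5-enoate | C=C(C)C[C@H](C(=O)N1[C@H](Cc2ccccc2)COC1=O)CC(=O)OC | intermediate
11 | methyl (3S)-3-[methoxy(methyl)carbamoyl]-5-methylhex-5-enoate | C=C(C)C[C@H](C(=O)N(C)OC)CC(=O)OC | intermediate
12 | methyl (3S,5E)-3-[methoxy(methyl)carbamoyl]-5-methyl-6-(4,4,5,5-tetramethyl-1,3,2-dioxaborolan-2-yl)hex-5-enoate | C/C(=C\B1OC(C)(C)C(C)(C)O1)C[C@H](C(=O)N(C)OC)CC(=O)OC | intermediate
13 | methyl (3S,5E)-6-{[(2E)-4-{[tert-butyl(dimethyl)silyl]oxy}-2-(propan-2-yl)but-2-en-1-yl]oxy}-3-[methoxy(methyl)carbamoyl]-5-methylhex-5-enoate | C/C(=C\OC/C(C(C)C)=C/CO[Si](C)(C)C(C)(C)C)C[C@H](C(=O)N(C)OC)CC(=O)OC | intermediate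
14 | methyl (3S,5E)-6-{[(2E)-4-hydroxy-2-(propan-2-yl)but-2-en-1-yl]oxy}-3-[methoxy(methyl)carbamoyl]-5-methylhex-5-enoate | C/C(=C\OC/C(C(C)C)=C/CO)C[C@H](C(=O)N(C)OC)CC(=O)OC | intermediate
15 | methyl (3S,5E)-6-{[(2E)-4-bromo-2-(propan-2-yl)but-2-en-1-yl]oxy}-3-[methoxy(methyl)carbamoyl]-5-methylhex-5-enoate | C/C(=C\OC/C(C(C)C)=C/CBr)C[C@H](C(=O)N(C)OC)CC(=O)OC | intermediate
16 | potassium ester enolate of 15 (enolate geometry not defined) | [K+].C/C(=C\OC/C(C(C)C)=C/CBr)C[C@H](C(=O)N(C)OC)C=C([O-])OC | intermediate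
17 | methyl (2E,5S,6S,8E)-5-[methoxy(methyl)carbamoyl]-3-methyl-9-(propan-2-yl)-1-oxacyclodeca-2,8-diene-6-carboxylate | COC(=O)[C@H]1C/C=C(C(C)C)/CO/C=C(C)/C[C@@H]1C(=O)N(C)OC | intermediate
18 | ring-C aldehyde: methyl 4-formyl-2-[methoxy(methyl)carbamoyl]-4-methyl-5-(3-methylbut-1-en-2-yl)cyclohexane-1-carboxylate (chair; formyl, alkenyl, ester and amide equatorial, C-methyl axial) | O=C[C@]1(C)C[C@H](C(=O)N(C)OC)[C@@H](C(=O)OC)C[C@H]1C(=C)C(C)C | intermediate
19 | methyl 6-[methoxy(methyl)carbamoyl]-7a-methyl-1-oxo-3-(propan-2-yl)octahydro-1H-indene-5-carboxylate (trans-fused; 7aβ-CH3, 3aα-H, 3α-isopropyl, 5β-ester, 6α-amide) | O=C1C[C@@H](C(C)C)[C@@H]2C[C@H](C(=O)OC)[C@@H](C(=O)N(C)OC)C[C@@]12C | intermediate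
20 | methyl 1β-hydroxy-6-[methoxy(methyl)carbamoyl]-7a-methyl-3-(propan-2-yl)octahydro-1H-indene-5-carboxylate (other centres as in 19) | O[C@@H]1C[C@@H](C(C)C)[C@@H]2C[C@H](C(=O)OC)[C@@H](C(=O)N(C)OC)C[C@@]12C | intermediate
21 | methyl 1β-{[tert-butyl(dimethyl)silyl]oxy}-6-[methoxy(methyl)carbamoyl]-7a-methyl-3-(propan-2-yl)octahydro-1H-indene-5-carboxylate | CC(C)(C)[Si](C)(C)O[C@@H]1C[C@@H](C(C)C)[C@@H]2C[C@H](C(=O)OC)[C@@H](C(=O)N(C)OC)C[C@@]12C | intermediate
22 | cyclopent-2-en-1-one | O=C1C=CCC1 | starting material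
23 | ethyl glyoxylate (ethyl 2-oxoacetate) | CCOC(=O)C=O | starting material
24 | methylzinc (3S)-3-methylcyclopent-1-en-1-olate | C[C@H]1CCC(O[Zn]C)=C1 | intermediate
25 | zinc aldolate: ethyl 2-[(1S,2S)-2-methyl-5-oxocyclopentyl]-2-[(methylzincio)oxy]acetate (side chain trans to CH3; mixture at the carbinol carbon) | CCOC(=O)C(O[Zn]C)[C@H]1C(=O)CC[C@@H]1C | intermediate
26 | ethyl (2E)-2-[(2S)-2-methyl-5-oxocyclopentylidene]acetate | CCOC(=O)/C=C1/C(=O)CC[C@@H]1C | intermediate
27 | ethyl 2-[(1S,2S)-2-methyl-5-oxocyclopentyl]acetate (2,3-cis) | CCOC(=O)C[C@@H]1C(=O)CC[C@@H]1C | intermediate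
28 | (1R,2S,3S)-2-(2-hydroxyethyl)-3-methylcyclopentan-1-ol (all-cis) | OCC[C@@H]1[C@H](O)CC[C@@H]1C | intermediate
29 | triethyl({(1R,2S,3S)-3-methyl-2-[2-(triethylsilyloxy)ethyl]cyclopentyl}oxy)silane | CC[Si](CC)(CC)OCC[C@@H]1[C@H](O[Si](CC)(CC)CC)CC[C@@H]1C | intermediate
30 | {[(1R,2S,3S)-2-(2-bromoethyl)-3-methylcyclopentyl]oxy}(triethyl)silane | BrCC[C@@H]1[C@H](O[Si](CC)(CC)CC)CC[C@@H]1C | intermediate
31 | bromo(2-{(1S,2S,5R)-2-methyl-5-[(triethylsilyl)oxy]cyclopentyl}ethyl)magnesium | Br[Mg]CC[C@@H]1[C@H](O[Si](CC)(CC)CC)CC[C@@H]1C | intermediate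
32 | ketone: 21 with the amide replaced by a 3-[(1S,2S,5R)-2-methyl-5-(triethylsilyloxy)cyclopentyl]propanoyl group | CC(C)(C)[Si](C)(C)O[C@@H]1C[C@@H](C(C)C)[C@@H]2C[C@H](C(=O)OC)[C@@H](C(=O)CC[C@@H]3[C@H](O[Si](CC)(CC)CC)CC[C@@H]3C)C[C@@]12C | intermediate
33 | bis-methylenated compound: 32 with C(=CH2) in place of the ketone and 1-methoxyethenyl in place of the ester | CC(C)(C)[Si](C)(C)O[C@@H]1C[C@@H](C(C)C)[C@@H]2C[C@H](C(=C)OC)[C@@H](C(=C)CC[C@@H]3[C@H](O[Si](CC)(CC)CC)CC[C@@H]3C)C[C@@]12C | intermediate
34 | hydroxy ketone: C9 acetyl, C11 C(=CH2) side chain ending in the (1R,2S,3S)-2-substituted 3-methylcyclopentan-1-ol, 17-O-silyl ether | CC(C)(C)[Si](C)(C)O[C@@H]1C[C@@H](C(C)C)[C@@H]2C[C@H](C(C)=O)[C@@H](C(=C)CC[C@@H]3[C@H](O)CC[C@@H]3C)C[C@@]12C | intermediate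
35 | diketone: 34 with the ring-A carbinol oxidised to the 2,3-cis cyclopentanone | CC(C)(C)[Si](C)(C)O[C@@H]1C[C@@H](C(C)C)[C@@H]2C[C@H](C(C)=O)[C@@H](C(=C)CC[C@@H]3C(=O)CC[C@@H]3C)C[C@@]12C | intermediate
36 | 17-O-[tert-butyl(dimethyl)silyl] ether of the target | C=C1CC[C@@H]2/C(=C(/C)[C@H]3C[C@H]4[C@H](C(C)C)C[C@@H](O[Si](C)(C)C(C)(C)C)[C@]4(C)C[C@H]13)CC[C@@H]2C | intermediate
37 | CNP0510481.1 | C=C1CC[C@@H]2/C(=C(/C)[C@H]3C[C@H]4[C@H](C(C)C)C[C@@H](O)[C@]4(C)C[C@H]13)CC[C@@H]2C | target

**Summary**

Total step count: 24. Longest linear sequence: 17 steps (steps 3–13 and 19–24).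

Steps most likely to fail:

Step 10 (ring closure to the ten-membered oxacycle). The enolate may alkylate another molecule instead of its own bromide (oligomers), the base may cause 1,4-elimination of HBr from the allylic bromide, or the strained ring may rearrange during handling. Fallback, setting out from 1 and 11 and coming back at 17: the ring is closed at the C–O bond instead.
- 1 is reduced with NaAlH2(OCH2CH2OCH3)2 at −20 °C (aluminium on the distal carbon) and iodinated to (2Z)-4-{[tert-butyl(dimethyl)silyl]oxy}-3-iodobut-2-en-1-ol F1.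
- Negishi coupling with i-PrZnBr gives (2E)-4-{[tert-butyl(dimethyl)silyl]oxy}-3-(propan-2-yl)but-2-en-1-ol F2, and an Appel reaction gives {[(2E)-4-bromo-2-(propan-2-yl)but-2-en-1-yl]oxy}(tert-butyl)dimethylsilane F3.
- The lithium ester enolate of 11 (LiN(i-Pr)2, THF, −78 °C) is alkylated intermolecularly with F3 to methyl (2S,3S)-2-[(2E)-4-{[tert-butyl(dimethyl)silyl]oxy}-3-(propan-2-yl)but-2-en-1-yl]-3-[methoxy(methyl)carbamoyl]-5-methylhex-5-enoate F4 (C2 epimers tolerated).
- Cross-metathesis with vinylboronic acid pinacol ester gives the alkenylboronate methyl (2S,3S,5E)-2-[(2E)-4-{[tert-butyl(dimethyl)silyl]oxy}-3-(propan-2-yl)but-2-en-1-yl]-3-[methoxy(methyl)carbamoyl]-5-methyl-6-(4,4,5,5-tetramethyl-1,3,2-dioxaborolan-2-yl)hex-5-enoate F5, and HF·pyridine gives the hydroxy boronate methyl (2S,3S,5E)-2-[(2E)-4-hydroxy-3-(propan-2-yl)but-2-en-1-yl]-3-[methoxy(methyl)carbamoyl]-5-methyl-6-(4,4,5,5-tetramethyl-1,3,2-dioxaborolan-2-yl)hex-5-enoate F6.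
- An intramolecular Cu(OAc)2/Et3N alkenylboronate–alcohol coupling at 0.002 M closes the ring to 17.

Step 11 (key step). The rearrangement itself should be reliable, but the acyl rhodium hydride from the neopentyl-type aldehyde may lose CO, or hydride insertion into the hindered 1,1-disubstituted alkene may be too slow, so that ring D does not close. Fallback, setting out from 17 and coming back at 20: 17 is heated without catalyst and aldehyde 18 is isolated. (CH3)2AlCl in CH2Cl2 at −78 °C promotes an intramolecular carbonyl-ene reaction that forms C16–C17 and should give methyl 1β-hydroxy-6-[methoxy(methyl)carbamoyl]-7a-methyl-3-(propan-2-ylidene)octahydro-1H-indene-5-carboxylate F7. Hydroxyl-directed hydrogenation with [Ir(cod)(PCy3)(py)]PF6 and H2 then delivers hydrogen to C15 from the face of the 17-hydroxyl group and gives 20. A 17-epimer would be corrected by Dess–Martin oxidation to 19 and step 12.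

Step 23 (McMurry ring closure). Under the hot, Lewis-acidic low-valent titanium conditions the ring-A ketone may enolise and epimerise at its α-carbon before coupling, the coupling may stop at the pinacol stage, or intermolecular coupling may compete. Fallback, setting out from 35 and coming back at 36: SmI2 (THF, 25 °C, high dilution) effects intramolecular pinacol coupling under neutral conditions to the cis-diol of the future ring-A/B alkene (17-O-silyl ether) F8. 1,1'-Thiocarbonyldiimidazole converts it into the cyclic thionocarbonate of that diol F9, and Corey–Winter olefination with 1,3-dimethyl-2-phenyl-1,3,2-diazaphospholidine at 40 °C gives 36 stereospecifically.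

Further compounds
F1 | step 10 | (2Z)-4-{[tert-butyl(dimethyl)silyl]oxy}-3-iodobut-2-en-1-ol | OC/C=C(I)/CO[Si](C)(C)C(C)(C)C
F2 | step 10 | (2E)-4-{[tert-butyl(dimethyl)silyl]oxy}-3-(propan-2-yl)but-2-en-1-ol | OC/C=C(C(C)C)/CO[Si](C)(C)C(C)(C)C
F3 | step 10 | {[(2E)-4-bromo-2-(propan-2-yl)but-2-en-1-yl]oxy}(tert-butyl)dimethylsilane | BrC/C=C(C(C)C)/CO[Si](C)(C)C(C)(C)C
F4 | step 10 | methyl (2S,3S)-2-[(2E)-4-{[tert-butyl(dimethyl)silyl]oxy}-3-(propan-2-yl)but-2-en-1-yl]-3-[methoxy(methyl)carbamoyl]-5-methylhex-5-enoate | C=C(C)C[C@H](C(=O)N(C)OC)[C@H](C/C=C(C(C)C)/CO[Si](C)(C)C(C)(C)C)C(=O)OC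
F5 | step 10 | methyl (2S,3S,5E)-2-[(2E)-4-{[tert-butyl(dimethyl)silyl]oxy}-3-(propan-2-yl)but-2-en-1-yl]-3-[methoxy(methyl)carbamoyl]-5-methyl-6-(4,4,5,5-tetramethyl-1,3,2-dioxaborolan-2-yl)hex-5-enoate | C/C(=C\B1OC(C)(C)C(C)(C)O1)C[C@H](C(=O)N(C)OC)[C@H](C/C=C(C(C)C)/CO[Si](C)(C)C(C)(C)C)C(=O)OC
F6 | step 10 | methyl (2S,3S,5E)-2-[(2E)-4-hydroxy-3-(propan-2-yl)but-2-en-1-yl]-3-[methoxy(methyl)carbamoyl]-5-methyl-6-(4,4,5,5-tetramethyl-1,3,2-dioxaborolan-2-yl)hex-5-enoate | C/C(=C\B1OC(C)(C)C(C)(C)O1)C[C@H](C(=O)N(C)OC)[C@H](C/C=C(C(C)C)/CO)C(=O)OC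
F7 | step 11 | methyl 1β-hydroxy-6-[methoxy(methyl)carbamoyl]-7a-methyl-3-(propan-2-ylidene)octahydro-1H-indene-5-carboxylate | O[C@@H]1CC(=C(C)C)[C@@H]2C[C@H](C(=O)OC)[C@@H](C(=O)N(C)OC)C[C@@]12C
F8 | step 23 | cis-diol of the future ring-A/B alkene, 17-O-silyl ether (the two carbinol centres not defined) | C=C1CC[C@@H]2C(O)(C(C)(O)[C@H]3C[C@H]4[C@H](C(C)C)C[C@@H](O[Si](C)(C)C(C)(C)C)[C@]4(C)C[C@H]13)CC[C@@H]2C
F9 | step 23 | cyclic thionocarbonate of F8 | C=C1CC[C@@H]2C3(OC(=S)OC3(C)[C@H]4C[C@H]5[C@H](C(C)C)C[C@@H](O[Si](C)(C)C(C)(C)C)[C@]5(C)C[C@H]14)CC[C@@H]2C
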